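A small charge of starting material, 13 mM, stands in Friday's flask with 0.650 mM of protic impurity, and we want the top of its open dimer.

| flask | starting material | protic impurity | remark | time |
|---|---|---|---|---|
| Friday's | 13 mM | 0.65 mM | the very flask that is asked about, followed so far |  |
| Thursday's | 26 mM | 0.65 mM | run made earlier |  |
| flask | 13 mM | 0.650 mM |  | 10 h |

| run | time / h | open dimer / % | ring / % |
|---|---|---|---|
| Friday's | 0.0667 | 6 | 27 |
| Friday's | 0.200 | 6 | 53 |
| Friday's | 0.500 | 5 | 74 |
| Friday's | 1.33 | 1 | 88 |
| Friday's | 4.00 | 4 | 100 |
| Thursday's | 0.0667 | 10 | 20 |
| Thursday's | 0.200 | 14 | 48 |
| Thursday's | 0.667 | 13 | 81 |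
| Thursday's | 2.00 | 3 | 94 |
| Thursday's | 8.00 | 0 | 102 |

(scatter of a reading: 2 percentage points)

- when, up to 10 h, the flask holds most open dimer
- the amount of open dimer, in percent of the starting material charged, at that time
- earliest time at which at least nineteen twentieths of that best amount are there
- latest time at which they still are

- percentages count the starting material that a species holds: one open dimer counts as two
- the numbers in the tables scatter by 2 percentage points (one standard deviation)

1. We work in logarithms. Both runs were read at 0.200 h: Friday's 13 mM shows 6% open dimer and Thursday's 26 mM shows 14%. The slope n is the common logarithm of the ratio of shares over that of the ratio of charges. It comes to 1.22. A slope of one means the share follows the charge.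

2. Thursday's run gives 5.38 M⁻¹ for the dimer load D, its highest reading of open dimer divided by its charge. D is an empirical scaling number.

3. First way: D times Friday's charge gives 6.99%. Second way: Friday's own reading gives 6%. The two come from different runs, so they can check each other.

4. They part by 1 percentage point, inside the scatter of 2 points. Friday's reading carries that full scatter, while the scaled reading carries half of it. So the first way is less noisy, but Friday's reading borrows no other run. The first way is the one that cheats: it takes a slope of one, where the readings gave 1.22. We commit to 6.99% as the less noisy figure and keep that assumption in view.

5. The forecast reasons that “The dimer share doubles when the charge doubles”. It puts the best at 6.5%, between 5.5% and 7.8%, at 0.27 h, with the window from 0.17 h to 0.38 h. Our figure stands above its number.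

6. Friday's flask reaches 8.01% at 0.279 h, and the window asked for runs from 0.183 h to 0.418 h. The forecast's four numbers hold within tolerance, and our reckoning lies 1 point below the flask.

    starting material + protic impurity → quenched substrate (k = 610 M⁻¹ min⁻¹)
    2 starting material ⇌ open dimer (K = 47.0 M⁻¹, k = 0.720 M⁻¹ min⁻¹)
    starting material → ring (k = 0.0710 min⁻¹)

The neighbouring flask keeps the protic impurity and the time but holds 52 mM of starting material. D times the neighbour's charge gives 28.0%, and the neighbouring flask reaches 25.5%.

(The numbers in the tables were computed on assumed constants; the scatter is artificial.)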